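All runs are simulated with made-up constants; scatter was added.

- Over 6.00 h the two earlier runs read very differently, so I hold each against ratios of the charges rather than against concentrations.

| flask | starting material | coupling partner | protic impurity | free catalyst | remark | time |
|---|---|---|---|---|---|---|
| east | 3 mM | 18 mM | 6 mM | 1.6 mM | run made earlier |  |
| south-east | 280 mM | 18 mM | 6 mM | 1.6 mM | run made earlier |  |
| Friday's | 2.0 mM | 18.0 mM | 6.00 mM | 1.6 mM |  | 6.0 h |
| Sunday's | 6.0 mM | 18.0 mM | 6.00 mM | 1.6 mM |  | 6.0 h |
| Thursday's | 20 mM | 18.0 mM | 6.00 mM | 1.6 mM |  | 6.0 h |
| Wednesday's | 60 mM | 18.0 mM | 6.00 mM | 1.6 mM |  | 6.0 h |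
| Monday's | 200 mM | 18.0 mM | 6.00 mM | 1.6 mM |  | 6.0 h |

| run | time / h | target / % |
|---|---|---|
| east | 0.333 | 10.3 |
| east | 1.00 | 29.3 |
| east | 1.50 | 36.1 |
| east | 2.50 | 44.1 |
| east | 4.00 | 46.2 |
| east | 5.00 | 47.4 |
| east | 6.00 | 47.1 |
| south-east | 0.333 | 1.0 |
| south-east | 1.00 | 3.9 |
| south-east | 1.50 | 4.2 |
| south-east | 2.50 | 4.8 |
| south-east | 4.00 | 6.0 |
| south-east | 5.00 | 5.7 |
| south-east | 6.00 | 6.9 |

(each reading ± 0.5 percentage points)

- the numbers in the tables scatter with a standard deviation of 0.5 percentage points
- "hardly changes" means that all values lie within two and a half points (for a concentration: within two and a half percent of the largest)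
- a step back or a flat step of under half a point counts as no turn

1. amount of target at the end, in percent of the starting material charged for Friday's, Sunday's, Thursday's, Wednesday's, Monday's, in this order
2. the course of these numbers from the first flask to the last (falls, then rises / falls all the way / rises, then falls / rises all the way / hardly changes)

- On the fastest rung, the south-east run reads 3.9% of its charge within 1.00 h. That is 6.83 target per free catalyst charged, so one catalytic turn takes about 8.79 min on average.
- On the next rung the east run flattens: it reads 44.1% at 2.50 h and 47.1% at 6.00 h. That is close to half, and I take the even split as the zero of my scale. I read it as two routes sharing the starting material, one to target and one to a loss through the protic impurity, whose charge is twice that of the east run's starting material.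
- On the slowest rung the south-east run creeps from 4.2% at 1.50 h to 6.9% at 6.00 h. The coupling partner's charge is 6.43% of that run's starting material, and the last reading lies within about one scatter of this. I therefore read the coupling partner as the limiting reagent there.
- Monday's flask has 9.00% as its ceiling, the coupling partner's charge as a fraction of the starting material's charge, and this is the quantity I carry.
- My own reckoning puts Monday's target just under that ceiling and Wednesday's just under its ceiling of 30.0%, with Friday's and Sunday's near the even split. In Thursday's flask the impurity's charge is 30.0% of the starting material, so if the impurity is all taken up, 70.0% stays open to target, more than the east run's last reading. So I expect the row to rise, then fall.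
- The forecast gives 48%, 43%, 30%, 16% and 7.5%, a course that falls all the way, and holds that the “coupling-partner ceiling of 18 mM is not reached”. It differs from my reckoning in the course, at Thursday's flask and at Wednesday's flask.
- The flasks give 46.6%, 49.5%, 60.1%, 29.2% and 8.91%, so the row rises, then falls, and Thursday's flask stands at 60.1% against the forecast's 30%.

    starting material + free catalyst ⇌ catalyst intermediate A (K = 86.0 M⁻¹, k = 0.190 M⁻¹ s⁻¹)
    coupling partner + catalyst intermediate A → catalyst intermediate B (k = 0.160 M⁻¹ s⁻¹)
    catalyst intermediate B ⇌ by-product + catalyst intermediate C (K = 1.60 M, k = 0.0800 s⁻¹)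
    catalyst intermediate C → free catalyst + target (k = 0.00670 s⁻¹)
    starting material + protic impurity → quenched substrate (k = 0.0340 M⁻¹ s⁻¹)

- Monday's flask ends at 8.91%, nearly all of its ceiling of 9.00%, with the coupling partner at 0.934% of its own charge after 6.00 h. Scaled by the charges, the ceiling of Wednesday's flask is 30.0%, and there the target stands at 29.2% with 2.62% of the coupling partner's charge left.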